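| flask | G | D | X | E | remark | time |
|---|---|---|---|---|---|---|
| Monday's | 0.025 M | 0.025 M | 2.5 equiv | 10 mol% | run made earlier |  |
| Friday's | 0.10 M | 0.10 M | 2.5 equiv | 10 mol% | run made earlier |  |
| flask | 0.050 M | 0.050 M | 2.50 equiv | 10 mol% |  | 15 min |

| run | time / min | L / % | Z / % |
|---|---|---|---|
| Monday's | 0.667 | 9.6 | 2.9 |
| Monday's | 1.50 | 16.4 | 6.1 |
| Monday's | 4.00 | 26.5 | 10.9 |
| Monday's | 10.0 | 37.5 | 15.6 |
| Friday's | 2.50 | 34.8 | 15.7 |
| Friday's | 5.00 | 44.5 | 16.0 |
| Friday's | 6.00 | 43.9 | 19.3 |
| Friday's | 10.0 | 45.9 | 17.1 |

(scatter of a reading: 1 percentage point)

- X is single-handed; G and D are mirror images of each other, charged as a racemate, each of them at the stated concentration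
- an excess is below zero if the other one leads
- the handed part of X does not stay in what it makes, so the products of the two hands are mirror images too

1. L and Z together, in percent of the G and D charged together, at 15 min
2. excess of L over Z in the product at 15 min
3. whether the exchange between G and D keeps pace with the reaction: how far the product's excess at 15 min gets from its value without exchange to its value with instant exchange (above 80% keeps pace, below 20% hardly takes part, else lags behind)

At late times I read Friday's run as nearly level, which is a reading of scattered points and no more: its readings from 5.00 min on average 62.2% of the charge for L and Z together, with L ahead by an excess of 43.9%. If pace goes with concentration, Friday's 5.00 min correspond in the new flask to 10.0 min, which is sooner than 15 min, so I take both averages for the new flask.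

Monday's first reading gives L over Z as 3.31, and I call this s, the selectivity factor, the rate of G to L over that of D to Z at equal amounts of the two; it is a reading, and its Z carries a scatter of 1 percentage point.

Two extreme flasks can be solved in the head. With instant exchange G and D stay equal, so L and Z form in the ratio s throughout, and the excess is s less one over s plus one, 53.6%. Without exchange I assume each falls in proportion to itself and to X, so dividing the two rates removes X, and integrating gives g, the fraction of G left, as d, the fraction of D left, raised to the power s. At my yield g and d must sum to 0.756, and one Newton step from 0.5 gives d = 0.593 and g = 0.163, an excess of 34.5%. These limits ask for the yield and s, not for what stops the flask.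

Friday's excess is higher than the limit without exchange and lower than the limit with instant exchange, 48.9% of the way, so I say the exchange lags behind.

The forecast gives 62%, 43%, a point below my excess, and lags behind, finding itself “about halfway between the limits”.

The flask gives 62.9% and 45.0%, and its exchange lags behind, 66% of the way where I had 48.9%.

    X + D → Z (k = 0.0287 L mol⁻¹ s⁻¹)
    E → J (k = 0.00284 s⁻¹)
    X + G → L (k = 0.0896 L mol⁻¹ s⁻¹)
    G + J ⇌ D + J, rate k4*[J]*[G] forward; the back reaction follows from the equilibrium constant (k = 3.95 L mol⁻¹ s⁻¹)
    2 X → Q (k = 0.0362 L mol⁻¹ s⁻¹)

In the neighbouring flask, the same but with 1.50 equiv of X, L and Z reach 48.2% at 15.0 min, with 1.81% of its X left. So g and d must sum to 1.04, and one step from 0.7 gives d = 0.712 and g = 0.324. Its excess without exchange is then 40.2%, while s keeps the upper limit at 53.6%. That flask's excess is 47.3%, which stands 52.7% of the way between them.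

The numbers in the tables stem from a simulated flask on assumed constants; noise was put on by code.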